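## Retrosynthetic overview

1. Feature: in the C6=C7 enol γ-lactone (O on C6, C19 as carbonyl), ring C carbon C8 on C7 lies trans to the lactone oxygen and cis to C5. This is the imprint of an anti addition of the C19 carboxylate oxygen and C8 across a C6≡C7 triple bond.
2. Key disconnection: O–C6 and C7–C8 are cut together. This opens the lactone and the seven-membered ring B to an (E)-(2-iodoaryl)methylidene 2-ethynylcyclohexanecarboxylic acid that holds only rings A and C.
3. C10=C20 is cut by aldol addition and dehydration into the ring C iodoaldehyde (from 1,2,4-trimethoxybenzene) and a regiodefined C1=C10 silyl enol ether of ring A.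
4. Ring A comes from Birch methylation of benzoic acid, oxidation to the dienone, copper hydride desymmetrisation (C4), conjugate alkynylation cis to the ester (C5) and a later CBS reduction (C1).
5. Ring order: C and A enter as six-membered rings, the lactone and ring B close in one operation, and the hydroxyquinone is unveiled last.

Key step: step 15

Remark: the icetexane (9(10→20)-abeo-abietane) atom numbers of the target are used for all intermediates. Ar = 2-iodo-3,5,6-trimethoxy-4-(propan-2-yl)phenyl, TBS = tert-butyldimethylsilyl, TMS = trimethylsilyl. In this numbering the target is (1R,4S,5R).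

Assumption: the antipode of Ph-BPE that leads to (S)-12 in step 8 has to be established on the first run. (S,S) is written here, and (R,R) is equally available.

## Route

Step 1
Reactants: 1 1,2,4-trimethoxybenzene
Product: 3 2-(2,3,6-trimethoxyphenyl)propan-2-ol, via aryllithium 2 (not isolated)
Conditions: n-BuLi, THF, 0 °C to rt; acetone, −78 °C to rt; H2O
Reagents that add atoms: acetone, CC(C)=O; n-butyllithium, [Li]CCCC (lithium, held only in 2)
Why: Directed ortho-lithiation takes out the C–H flanked by two methoxy groups (future C13), the most acidic and best chelated site, and the aryllithium adds to the carbonyl group of acetone.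

Step 2
Reactants: 3 2-(2,3,6-trimethoxyphenyl)propan-2-ol
Product: 4 1,2,4-trimethoxy-3-(propan-2-yl)benzene
Conditions: Et3SiH, CF3CO2H, CH2Cl2, 0 °C to rt
Reagents that add atoms: none
Why: Ionic hydrogenation: the tertiary benzylic alcohol, flanked by two donor oxygens, ionises in CF3CO2H and the cation is quenched by hydride transfer from Et3SiH, the methyl ethers being inert.

Step 3
Reactants: 4 1,2,4-trimethoxy-3-(propan-2-yl)benzene
Product: 5 1-iodo-2,4,5-trimethoxy-3-(propan-2-yl)benzene
Conditions: N-iodosuccinimide, CF3CO2H (cat.), MeCN, rt
Reagents that add atoms: N-iodosuccinimide, O=C1CCC(=O)N1I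
Why: Electrophilic aromatic iodination goes to the free position para to the C12 methoxy and ortho to the C14 methoxy group (future C8), the site at which 1,2,4-trialkoxybenzenes are regularly halogenated, while the other free position has only one ortho donor.

Step 4
Reactants: 5 1-iodo-2,4,5-trimethoxy-3-(propan-2-yl)benzene
Product: 6 2-iodo-3,5,6-trimethoxy-4-(propan-2-yl)benzaldehyde
Conditions: Cl2CHOMe, TiCl4, CH2Cl2, −40 to 0 °C; ice-water
Reagents that add atoms: dichloromethyl methyl ether, COC(Cl)Cl (formyl carbon); water, O (formyl oxygen)
Why: Rieche formylation can only strike the last free ring position (future C9), which is activated by the ortho C11 methoxy group that also anchors TiCl4, and the low temperature is meant to hold back ipso attack at the C–I carbon.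

Step 5
Reactants: 7 benzoic acid
Product: 9 1-methylcyclohexa-2,5-diene-1-carboxylic acid, via dilithium dienediolate 8 (not isolated)
Conditions: Li, NH3(l)/THF, −78 °C; MeI; NH4Cl; aq. HCl
Reagents that add atoms: iodomethane, CI; lithium, [Li] (held only in 8)
Why: Birch reduction–alkylation: dissolving-metal reduction of the benzoate stops at the cross-conjugated dienediolate, which is methylated at the carbon alpha to the carboxylate and so builds the still prochiral quaternary C4.

Step 6
Reactants: 9 1-methylcyclohexa-2,5-diene-1-carboxylic acid
Product: 10 methyl 1-methylcyclohexa-2,5-diene-1-carboxylate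
Conditions: MeI, K2CO3, DMF, rt
Reagents that add atoms: iodomethane, CI
Why: SN2 O-alkylation of the potassium carboxylate gives the ester without acid, which could trigger rearrangement of the 1,4-diene.

Step 7
Reactants: 10 methyl 1-methylcyclohexa-2,5-diene-1-carboxylate
Product: 11 methyl 1-methyl-4-oxocyclohexa-2,5-diene-1-carboxylate
Conditions: Rh2(caprolactamate)4 (1 mol %), t-BuOOH (5 equiv), K2CO3 (0.5 equiv), CH2Cl2, rt
Reagents that add atoms: tert-butyl hydroperoxide, CC(C)(C)OO
Why: Catalytic allylic C–H oxidation (tert-butylperoxyl radical chain) attacks the doubly allylic CH2, the weakest C–H bonds present, and the quaternary carbon rules out aromatisation, so the cross-conjugated dienone should result.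

Step 8
Reactants: 11 methyl 1-methyl-4-oxocyclohexa-2,5-diene-1-carboxylate
Product: 12 methyl (S)-1-methyl-4-oxocyclohex-2-ene-1-carboxylate
Conditions: Cu(OAc)2 (5 mol %), (S,S)-Ph-BPE (5.5 mol %), (EtO)2MeSiH (1.1 equiv), t-BuOH (1.1 equiv), toluene, −20 °C
Reagents that add atoms: none
Why: Copper hydride catalysed asymmetric conjugate reduction, used as a desymmetrisation of a prochiral 4,4-disubstituted cyclohexa-2,5-dienone: the chiral phosphine–CuH complex reduces one of the two enantiotopic enone arms and thereby fixes C4 as (S), and any over-reduction should consume mainly the minor enantiomer.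

Step 9
Reactants: 12 methyl (S)-1-methyl-4-oxocyclohex-2-ene-1-carboxylate; 13 trimethylsilylacetylene
Product: 16 methyl (1S,2R)-4-(tert-butyldimethylsilyloxy)-1-methyl-2-[(trimethylsilyl)ethynyl]cyclohex-3-ene-1-carboxylate (alkyne cis to the ester), via lithium acetylide 14 (not isolated), via zinc acetylide 15 (not isolated)
Conditions: 13, n-BuLi, Et2O, −78 °C; ZnBr2, THF, 0 °C; then 12, TBSOTf, −40 °C
Reagents that add atoms: tert-butyldimethylsilyl trifluoromethanesulfonate, CC(C)(C)[Si](C)(C)OS(=O)(=O)C(F)(F)F; n-butyllithium, [Li]CCCC (lithium, held only in 14); zinc dibromide, Br[Zn]Br (zinc and bromine, held only in 15)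
Why: Silyl triflate promoted conjugate addition of an alkynylzinc halide, a known answer to the failure of plain alkynyl metals with s-trans cyclic enones: the slim nucleophile attacks the O-silylated enone axially at C5, anti to the pseudoaxial C4 methyl group (the better sigma donor toward the allyl cation) and on the face where the pseudoequatorial ester carbonyl can hold zinc, which should set C5 as (R) with the alkyne cis to the ester, and the enolate is stored regiospecifically as the C1=C10 silyl enol ether.

Step 10
Reactants: 16 methyl (1S,2R)-4-(tert-butyldimethylsilyloxy)-1-methyl-2-[(trimethylsilyl)ethynyl]cyclohex-3-ene-1-carboxylate; 6 2-iodo-3,5,6-trimethoxy-4-(propan-2-yl)benzaldehyde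
Product: 17 methyl (1S,2R)-3-[Ar(hydroxy)methyl]-1-methyl-4-oxo-2-[(trimethylsilyl)ethynyl]cyclohexane-1-carboxylate (mixture at C10 and C20)
Conditions: TiCl4, CH2Cl2, −78 °C; H2O
Reagents that add atoms: none
Why: Mukaiyama aldol addition: the TiCl4-chelated aldehyde (CHO and ortho methoxy) is attacked by C10 of the silyl enol ether only, so the regiochemistry that a free ketone could not give is secured, and the uncontrolled C10 and C20 stereocentres are erased in step 11.

Step 11
Reactants: 17 methyl (1S,2R)-3-[Ar(hydroxy)methyl]-1-methyl-4-oxo-2-[(trimethylsilyl)ethynyl]cyclohexane-1-carboxylate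
Product: 19 methyl (1S,2R,3E)-3-(Ar-methylidene)-1-methyl-4-oxo-2-[(trimethylsilyl)ethynyl]cyclohexane-1-carboxylate, via benzylic mesylate 18 (not isolated)
Conditions: MsCl, Et3N, CH2Cl2, 0 °C; DBU, 0 °C to rt
Reagents that add atoms: methanesulfonyl chloride, CS(=O)(=O)Cl (held only in 18)
Why: Mesylation and E1cB elimination give the conjugated enone under thermodynamic control as the (E) isomer, aryl anti to the carbonyl group and syn to C5, whose alkynyl group turns axial to escape A(1,3) strain.

Step 12
Reactants: 19 methyl (1S,2R,3E)-3-(Ar-methylidene)-1-methyl-4-oxo-2-[(trimethylsilyl)ethynyl]cyclohexane-1-carboxylate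
Product: 20 methyl (1S,2R,3E,4R)-3-(Ar-methylidene)-4-hydroxy-1-methyl-2-[(trimethylsilyl)ethynyl]cyclohexane-1-carboxylate
Conditions: (S)-2-methyl-CBS-oxazaborolidine (20 mol %), catecholborane, toluene, −78 °C; MeOH/H2O
Reagents that add atoms: none
Why: Corey–Bakshi–Shibata reduction: the (S)-oxazaborolidine reads the alkylidene arm (C10) as the large and C2H2 as the small substituent and delivers hydride 1,2 to the alpha face, which is also the face remote from the axial C5 alkyne (matched case), setting C1 as (R) with the hydroxyl cis to alkyne and ester.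

Step 13
Reactants: 20 methyl (1S,2R,3E,4R)-3-(Ar-methylidene)-4-hydroxy-1-methyl-2-[(trimethylsilyl)ethynyl]cyclohexane-1-carboxylate
Product: 21 methyl (1S,2R,3E,4R)-3-(Ar-methylidene)-4-(tert-butyldimethylsilyloxy)-1-methyl-2-[(trimethylsilyl)ethynyl]cyclohexane-1-carboxylate
Conditions: TBSOTf, 2,6-lutidine, CH2Cl2, 0 °C
Reagents that add atoms: tert-butyldimethylsilyl trifluoromethanesulfonate, CC(C)(C)[Si](C)(C)OS(=O)(=O)C(F)(F)F
Why: Silylation of the hindered allylic alcohol with the reactive triflate caps the C1 oxygen, which lies 1,3-cis to the alkyne and would otherwise compete as a nucleophile in step 15 or lactonise onto C19.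

Step 14
Reactants: 21 methyl (1S,2R,3E,4R)-3-(Ar-methylidene)-4-(tert-butyldimethylsilyloxy)-1-methyl-2-[(trimethylsilyl)ethynyl]cyclohexane-1-carboxylate
Product: 22 (1S,2R,3E,4R)-3-(Ar-methylidene)-4-(tert-butyldimethylsilyloxy)-2-ethynyl-1-methylcyclohexane-1-carboxylic acid
Conditions: LiOH, THF/MeOH/H2O, 55 °C; 1 M HCl to pH 4
Reagents that add atoms: lithium hydroxide, [Li+].[OH-] (oxygen of the new acid OH)
Why: Saponification (acyl–oxygen cleavage) of the methyl ester and hydroxide-induced protodesilylation of the alkynylsilane run in one pot, while the secondary TBS ether, the aryl iodide and the aryl methyl ethers are stable to aqueous LiOH.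

Step 15
Reactants: 22 (1S,2R,3E,4R)-3-(Ar-methylidene)-4-(tert-butyldimethylsilyloxy)-2-ethynyl-1-methylcyclohexane-1-carboxylic acid
Product: 23 tetracyclic enol lactone, (1R,4S,5R)-1-(tert-butyldimethylsilyloxy)-11,12,14-trimethoxyicetexa-6,8,11,13,10(20)-pentaen-19,6-olide
Conditions: Pd(PPh3)4 (10 mol %), Cs2CO3 (2 equiv), DMF (0.002 M, slow addition of 22), 70 °C
Reagents that add atoms: none
Why: Proposed new method: oxidative addition of the C8–I bond to zerovalent palladium gives an arylpalladium iodide whose metal π-binds the axial C6≡C7 group placed next to it by the (E)-alkene, the caesium C19 carboxylate then adds to C6 on the side away from the metal, and the alkenyl(aryl)palladium species, an eight-membered metallacycle, collapses by C7–C8 reductive elimination. The closest known reaction type is the intermolecular palladium-catalysed arylative lactonisation of pent-4-ynoic acids with aryl iodides to (E)-5-arylidenebutyrolactones, and tying the aryl iodide to the alkynoic acid so that a carbocycle closes at the same time is the untested part. The lactone closes 5-exo-dig (O–C6), and ring B closes as a seven-membered ring in the reductive elimination, formally 7-endo with respect to the alkyne. No stereocentre is formed and C1, C4 and C5 are untouched, while the anti addition puts C8 trans to the lactone oxygen and cis to C5, which is what a double bond inside ring B demands. The step needs carboxylate attack to outrun 6-exo-dig syn-carbopalladation (C8 to C6) and intermolecular arylation of the terminal alkyne. A preformed, weakly solvated carboxylate cis and gauche to the alkyne, the polar solvent, high dilution and the silyl cap on the C1 oxygen are meant to secure this.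

Step 16
Reactants: 23 tetracyclic enol lactone trimethyl ether
Product: 24 12-O-methyl-1-O-TBS derivative of the target
Conditions: (NH4)2Ce(NO3)6 (2.5 equiv), MeCN/H2O 4:1, 0 °C
Reagents that add atoms: water, O (the two quinone oxygens)
Why: Oxidative demethylation of a hydroquinone dimethyl ether: two one-electron oxidations of the most electron-rich pi system with attack of water at C11 and C14 expel two molecules of methanol and leave the 12-methoxy-1,4-quinone, fast enough at 0 °C to spare the enol lactone and the silyl ether.

Step 17
Reactants: 24 12-O-methyl-1-O-TBS derivative of the target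
Product: 25 1-O-TBS derivative of the target
Conditions: BCl3 (2 equiv), CH2Cl2, −78 to −40 °C; pH 4 buffer
Reagents that add atoms: none
Why: Lewis acid ether cleavage: BCl3 chelates the C11 carbonyl and the C12 methoxy oxygen of the vinylogous ester and chloride removes the methyl group by SN2, a non-hydrolytic route chosen because aqueous base would open the enol lactone first.

Step 18
Reactants: 25 1-O-TBS derivative of the target
Product: 26 target
Conditions: HF·pyridine, THF, 0 °C to rt
Reagents that add atoms: none
Why: Fluoride-driven cleavage of the Si–O bond under mildly acidic, buffered conditions frees the C1 hydroxyl without touching the enol lactone, the hydroxyquinone or the three stereocentres.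

## Compound list

1 | 1,2,4-trimethoxybenzene | COc1ccc(OC)c(OC)c1 | starting material
2 | (2,3,6-trimethoxyphenyl)lithium | [Li]c1c(OC)ccc(OC)c1OC | intermediate
3 | 2-(2,3,6-trimethoxyphenyl)propan-2-ol | CC(C)(O)c1c(OC)ccc(OC)c1OC | intermediate
4 | 1,2,4-trimethoxy-3-(propan-2-yl)benzene | CC(C)c1c(OC)ccc(OC)c1OC | intermediate
5 | 1-iodo-2,4,5-trimethoxy-3-(propan-2-yl)benzene | CC(C)c1c(OC)c(I)cc(OC)c1OC | intermediate
6 | 2-iodo-3,5,6-trimethoxy-4-(propan-2-yl)benzaldehyde | CC(C)c1c(OC)c(I)c(C=O)c(OC)c1OC | intermediate
7 | benzoic acid | OC(=O)c1ccccc1 | starting material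
8 | dilithium (cyclohexa-2,5-dien-1-ylidene)methanediolate | [Li+].[Li+].[O-]C([O-])=C1C=CCC=C1 | intermediate
9 | 1-methylcyclohexa-2,5-diene-1-carboxylic acid | CC1(C=CCC=C1)C(=O)O | intermediate
10 | methyl 1-methylcyclohexa-2,5-diene-1-carboxylate | COC(=O)C1(C)C=CCC=C1 | intermediate
11 | methyl 1-methyl-4-oxocyclohexa-2,5-diene-1-carboxylate | COC(=O)C1(C)C=CC(=O)C=C1 | intermediate
12 | methyl (S)-1-methyl-4-oxocyclohex-2-ene-1-carboxylate | COC(=O)[C@@]1(C)CCC(=O)C=C1 | intermediate
13 | trimethylsilylacetylene | C#C[Si](C)(C)C | starting material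
14 | lithium (trimethylsilyl)acetylide | [Li]C#C[Si](C)(C)C | intermediate
15 | bromo[(trimethylsilyl)ethynyl]zinc | Br[Zn]C#C[Si](C)(C)C | intermediate
16 | methyl (1S,2R)-4-(tert-butyldimethylsilyloxy)-1-methyl-2-[(trimethylsilyl)ethynyl]cyclohex-3-ene-1-carboxylate | COC(=O)[C@@]1(C)CCC(O[Si](C)(C)C(C)(C)C)=C[C@H]1C#C[Si](C)(C)C | intermediate
17 | aldol adduct, mixture at C10 and C20 | COC(=O)[C@@]1(C)CCC(=O)C(C(O)c2c(I)c(OC)c(C(C)C)c(OC)c2OC)[C@H]1C#C[Si](C)(C)C | intermediate
18 | benzylic methanesulfonate of 17 | COC(=O)[C@@]1(C)CCC(=O)C(C(OS(C)(=O)=O)c2c(I)c(OC)c(C(C)C)c(OC)c2OC)[C@H]1C#C[Si](C)(C)C | intermediate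
19 | (E)-arylmethylidene ketone | COC(=O)[C@@]1(C)CCC(=O)/C(=C/c2c(I)c(OC)c(C(C)C)c(OC)c2OC)[C@H]1C#C[Si](C)(C)C | intermediate
20 | (1R)-allylic alcohol | COC(=O)[C@@]1(C)CC[C@@H](O)/C(=C/c2c(I)c(OC)c(C(C)C)c(OC)c2OC)[C@H]1C#C[Si](C)(C)C | intermediate
21 | C1 TBS ether | COC(=O)[C@@]1(C)CC[C@@H](O[Si](C)(C)C(C)(C)C)/C(=C/c2c(I)c(OC)c(C(C)C)c(OC)c2OC)[C@H]1C#C[Si](C)(C)C | intermediate
22 | (E)-2-iodobenzylidene ethynyl cyclohexanecarboxylic acid (key precursor) | OC(=O)[C@@]1(C)CC[C@@H](O[Si](C)(C)C(C)(C)C)/C(=C/c2c(I)c(OC)c(C(C)C)c(OC)c2OC)[C@H]1C#C | intermediate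
23 | tetracyclic enol lactone, trimethyl ether, C1 TBS ether (key product) | CC(C)c1c(OC)c(OC)c2c(C=C3OC(=O)[C@@]4(C)CC[C@@H](O[Si](C)(C)C(C)(C)C)C(=C2)[C@@H]34)c1OC | intermediate
24 | 12-O-methyl-1-O-TBS derivative of the target | CC(C)C1=C(OC)C(=O)C2=C(C=C3OC(=O)[C@@]4(C)CC[C@@H](O[Si](C)(C)C(C)(C)C)C(=C2)[C@@H]34)C1=O | intermediate
25 | 1-O-TBS derivative of the target | CC(C)C1=C(O)C(=O)C2=C(C=C3OC(=O)[C@@]4(C)CC[C@@H](O[Si](C)(C)C(C)(C)C)C(=C2)[C@@H]34)C1=O | intermediate
26 | target | CC(C)C1=C(O)C(=O)C2=C(C=C3OC(=O)[C@@]4(C)CC[C@@H](O)C(=C2)[C@@H]34)C1=O | target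

## Step count and risks

Total step count: 18. Longest linear sequence: 14 steps (steps 5 to 18, from benzoic acid 7). The aldehyde branch (steps 1 to 4) joins at step 10.

**1. Step 15.**
- What may go wrong: insertion of the alkyne into the aryl–palladium bond at C6 (6-exo-dig) may run faster than carboxylate attack. Intermolecular arylation of the terminal alkyne may lead to oligomers. Lactonisation without arylation may drain the substrate.
- Fallback, from 22 back to 23, by known chemistry: iodolactonisation (I2, NaHCO3, MeCN, 0 °C) adds the carboxylate oxygen and iodine anti across the alkyne and should give the (E)-iodomethylene lactone F1, with iodine on C7 trans to the ring oxygen.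
- The aryl and alkenyl C–I bonds of F1 are then joined by a Stille–Kelly coupling ((Me3Sn)2, Pd(PPh3)4, toluene, 90 °C, high dilution), which closes ring B and returns to 23.

**2. Step 9.**
- What may go wrong: poor facial selectivity between the methyl and the ester face, sluggish attack at the neopentyl beta carbon, or competing 1,2-addition.
- Fallback, from 12 and 13 (through 14) back to 16: stereocontrol is moved from the substrate to a catalyst.
- Me2AlCl converts 14 into dimethyl[(trimethylsilyl)ethynyl]aluminium F2. F2 is added to 12 under nickel catalysis (Ni(acac)2 with a C2-symmetric chiral bis(oxazoline) ligand, t-BuOMe, 0 °C), a known catalyst-controlled conjugate alkynylation of cyclic enones. The ligand antipode is chosen for delivery to the ester face.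
- The resulting dimethylaluminium enolate F3 is silylated in the same flask with TBSOTf to give 16.

**3. Step 17.**
- What may go wrong: loss of the silyl ether followed by ionisation at the allylic C1–O bond, or Lewis acid damage to the enol lactone, before the methyl group is removed.
- Fallback, from 24 back to 25: electrophilic ether cleavage is given up for nucleophilic dealkylation at the methyl carbon (LiI, EtOAc or 2,6-lutidine, 75 °C, then pH 4 buffer).
- The hydroxyquinone anion is as good a leaving group as a carboxylate. The enol lactone offers no sp3 C–O carbon to iodide, so only the vinylogous methyl ester should react. No new compound is made on the way.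

## Further compounds

F1 | step 15 | (E)-iodomethylene lactone (aryl iodide retained, C1 TBS ether) | O=C1O/C(=C/I)[C@@H]2/C(=C\c3c(I)c(OC)c(C(C)C)c(OC)c3OC)[C@H](O[Si](C)(C)C(C)(C)C)CC[C@]12C
F2 | step 9 | dimethyl[(trimethylsilyl)ethynyl]aluminium | C[Al](C)C#C[Si](C)(C)C
F3 | step 9 | dimethylaluminium enolate of the conjugate adduct | COC(=O)[C@@]1(C)CCC(O[Al](C)C)=C[C@H]1C#C[Si](C)(C)C
F0 | step 17 | none | none
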